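**Retrosynthetic overview**
1. Numbering (daucane): C1 quaternary ring-fusion carbon (CH3), C2/C3 cyclopentane CH2, C4 C(OH)(isopropyl), C5 ring-fusion CH, C6 CH–O–aroyl, C7 C=O, C8 C(CH3)OH, C9 CHOH, C10 CH2; β is the face of the C1 methyl group.
2. Endgame: target ⇐ desilylation ⇐ syn-dihydroxylation of a C8=C9 enone ⇐ conjugation of a C9=C10 alkene; the C6 aroyloxy group ⇐ Rubottom oxidation of a C6=C7 enol silane, then esterification.
3. Key disconnection: C1–C5 and C8–C9 together, by a gold-catalysed intramolecular (4+3) cycloaddition of an acyclic allene–silyloxydiene. The enabling feature is that these two bonds cut the cycloheptane into a three-carbon arc C1–C10–C9, whose middle carbon C10 is a bare CH2 (so an allene can serve), and a four-carbon arc C5–C6–C7–C8, whose C7 ketone can be carried as a 2-silyloxy-1,3-diene; the cyclopentane carbons C2–C3–C4 are the three-atom tether from C1 to C5.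
4. Acyclic precursor ⇐ Horner–Wadsworth–Emmons enone from an α-hydroxy aldehyde; the C4 carbinol ⇐ dioxolanone alkylation (self-regeneration of stereocentres) of (R)-2-hydroxy-3-methylbutanoic acid with an allenic iodide made by Johnson–Claisen rearrangement.
5. Ring order: cyclopentane and cycloheptane are formed together in the key step; no other carbocycle is made (the dioxolanone is a temporary auxiliary ring).

Key step: step 10

**Route**

Step 1
Reactants: 1 but-2-yn-1-ol; 2 triethyl orthoacetate
Product: 3 ethyl 3-methylpenta-3,4-dienoate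
Conditions: EtCO2H (cat.), neat, 140 °C, EtOH distilled off
Reagents that add atoms: none
Why: Johnson–Claisen rearrangement of the propargylic ketene acetal should give the 1,1-disubstituted allene by a [3,3] shift; no stereocentre is formed.

Step 2
Reactants: 3 ethyl 3-methylpenta-3,4-dienoate
Product: 4 3-methylpenta-3,4-dien-1-ol
Conditions: LiAlH4, Et2O, 0 °C
Reagents that add atoms: none
Why: Hydride reduction of the ester; the unactivated allene is inert to LiAlH4.

Step 3
Reactants: 4 3-methylpenta-3,4-dien-1-ol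
Product: 5 5-iodo-3-methylpenta-1,2-diene
Conditions: PPh3, I2, imidazole, CH2Cl2, 0 °C
Reagents that add atoms: iodine, II
Why: Appel-type iodination by SN2 displacement of the primary alkoxyphosphonium ion.

Step 4
Reactants: 6 (R)-2-hydroxy-3-methylbutanoic acid; 7 pivalaldehyde
Product: 8 (2R,5R)-2-tert-butyl-5-(propan-2-yl)-1,3-dioxolan-4-one
Conditions: TsOH·H2O (cat.), H2SO4 (cat.), pentane, reflux, water separator; recrystallisation
Reagents that add atoms: none
Why: Acid-catalysed acetalisation under thermodynamic control should place the tert-butyl group cis to the isopropyl group, and the cis isomer is purified by crystallisation.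

Step 5
Reactants: 8 (2R,5R)-2-tert-butyl-5-(propan-2-yl)-1,3-dioxolan-4-one; 5 5-iodo-3-methylpenta-1,2-diene
Product: 10 (2R,5R)-2-tert-butyl-5-(3-methylpenta-3,4-dien-1-yl)-5-(propan-2-yl)-1,3-dioxolan-4-one, via lithium enolate 9 (not isolated)
Conditions: LiN(iPr)2, THF, −78 °C; then 5, DMPU, −78 to −20 °C
Reagents that add atoms: none
Why: Enolate alkylation with self-regeneration of the stereocentre: the iodide should enter anti to the tert-butyl group, so the chain takes the place of the former hydrogen and the quaternary carbinol carbon (later C4) is set as R.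

Step 6
Reactants: 10 (2R,5R)-2-tert-butyl-5-(3-methylpenta-3,4-dien-1-yl)-5-(propan-2-yl)-1,3-dioxolan-4-one
Product: 11 (2R)-5-methyl-2-(propan-2-yl)hepta-5,6-diene-1,2-diol
Conditions: LiAlH4, THF, 0 °C to rt
Reagents that add atoms: none
Why: Hydride reduction of the acyl acetal releases the diol and reduces the liberated pivalaldehyde; the quaternary stereocentre is untouched.

Step 7
Reactants: 11 (2R)-5-methyl-2-(propan-2-yl)hepta-5,6-diene-1,2-diol
Product: 12 (2R)-2-hydroxy-5-methyl-2-(propan-2-yl)hepta-5,6-dienal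
Conditions: SO3·pyridine, DMSO, iPr2NEt, CH2Cl2, 0 °C; used crude
Reagents that add atoms: none
Why: Parikh–Doering oxidation can only touch the primary alcohol, causes no glycol cleavage, and the α-carbon has no hydrogen to epimerise.

Step 8
Reactants: 12 (2R)-2-hydroxy-5-methyl-2-(propan-2-yl)hepta-5,6-dienal; 13 diethyl (2-oxobutyl)phosphonate
Product: 14 (4E,6R)-6-hydroxy-9-methyl-6-(propan-2-yl)undeca-4,9,10-trien-3-one
Conditions: LiCl, iPr2NEt, MeCN, rt
Reagents that add atoms: none
Why: Horner–Wadsworth–Emmons olefination under Masamune–Roush conditions should give the E enone and tolerates the free tertiary alcohol.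

Step 9
Reactants: 14 (4E,6R)-6-hydroxy-9-methyl-6-(propan-2-yl)undeca-4,9,10-trien-3-one
Product: 15 (2Z,4E,6R)-9-methyl-6-(propan-2-yl)-3,6-bis(triethylsilyloxy)undeca-2,4,9,10-tetraene
Conditions: Et3SiOTf (2.5 equiv), Et3N, CH2Cl2, −78 to 0 °C
Reagents that add atoms: triethylsilyl trifluoromethanesulfonate, CC[Si](CC)(CC)OS(=O)(=O)C(F)(F)F
Why: O-silylation of the tertiary alcohol and soft enolisation of the ethyl ketone should give the Z silyl dienol ether, which places the future C8 methyl group on the outside of the s-cis diene.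

Step 10
Reactants: 15 (2Z,4E,6R)-9-methyl-6-(propan-2-yl)-3,6-bis(triethylsilyloxy)undeca-2,4,9,10-tetraene
Product: 16 4β,7-bis(triethylsilyloxy)-5αH-dauca-6,9-diene (trans-fused bicyclo[5.3.0]decadiene; 1β-CH3, 4α-isopropyl, 8β-CH3)
Conditions: [Au(IPr)(NCMe)]SbF6 (5 mol %; IPr = 1,3-bis(2,6-diisopropylphenyl)imidazol-2-ylidene), 2,6-di-tert-butyl-4-methylpyridine (10 mol %), 4 Å MS, CH2Cl2, 0 °C to rt
Reagents that add atoms: none
Why: The cationic monovalent gold centre should activate the allene as a gold-bound allyl cation spanning C1–C10–C9, which adds suprafacially across the s-cis 2-silyloxydiene C5=C6–C7=C8 in a concerted, asynchronous (4+3) cycloaddition to give a cycloheptenyl gold carbene at C10; a 1,2-hydride shift from C9, the only neighbour of the carbene that bears hydrogen, then forms the C9=C10 alkene and releases the catalyst. The closest known reaction type is the gold- or platinum-catalysed intramolecular (4C+3C) cycloaddition of allenedienes joined by a three-atom tether, which gives trans-fused bicyclo[5.3.0]decadienes. The cyclopentane closes by bonding of the diene terminus C5 to the allyl terminus C1 through the C2–C3–C4 tether (five-membered closure onto the cation terminus), and the cycloheptadiene closes as the (4+3) ring itself through the second bond C8–C9. C1 and C5 should be set trans (CH3 β, H α) by the exo-like transition state with the E C5=C6 bond; their absolute sense is set by the C4 stereocentre, whose isopropyl group should lie anti to C6 and whose silyloxy group should take the inside position; the transient C8 centre follows from the Z enol ether. The step needs (4+3) over (4+2) periselectivity, which the strongly donating carbene ligand secures by favouring hydride over alkyl migration, and chemoselectivity for the allene, which silylation of the C4 hydroxyl (no hydroalkoxylation) and the tether (only C5 can reach C1) secure.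

Step 11
Reactants: 16 4β,7-bis(triethylsilyloxy)-5αH-dauca-6,9-diene
Product: 18 6α-hydroxy-4β-(triethylsilyloxy)-5αH-dauc-9-en-7-one, via silyloxy epoxide 17 (not isolated)
Conditions: dimethyldioxirane (1.05 equiv), acetone/CH2Cl2, −78 °C; then AcOH, THF/H2O, 0 °C
Reagents that add atoms: dimethyldioxirane, CC1(C)OO1
Why: Rubottom oxidation: the electron-rich enol silane should be epoxidised in preference to the C9=C10 alkene and from the α face, away from the axial C1 methyl group, which sets C6 (oxygen α); mild hydrolysis unveils the C7 ketone.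

Step 12
Reactants: 19 4-hydroxybenzoic acid
Product: 21 4-(tert-butyldimethylsilyloxy)benzoic acid, via bis-silyl ester 20 (not isolated)
Conditions: tBuMe2SiCl (2.2 equiv), imidazole, DMF, rt; then AcOH/THF/H2O, rt
Reagents that add atoms: tert-butyldimethylsilyl chloride, CC(C)(C)[Si](C)(C)Cl
Why: Exhaustive silylation followed by selective hydrolysis of the labile silyl ester leaves the aryl silyl ether.

Step 13
Reactants: 18 6α-hydroxy-4β-(triethylsilyloxy)-5αH-dauc-9-en-7-one; 21 4-(tert-butyldimethylsilyloxy)benzoic acid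
Product: 22 6α-[4-(tert-butyldimethylsilyloxy)benzoyloxy]-4β-(triethylsilyloxy)-5αH-dauc-9-en-7-one
Conditions: DCC, DMAP (cat.), CH2Cl2, 0 °C to rt
Reagents that add atoms: none
Why: Steglich esterification acylates the only free hydroxyl with retention at C6.

Step 14
Reactants: 22 6α-[4-(tert-butyldimethylsilyloxy)benzoyloxy]-4β-(triethylsilyloxy)-5αH-dauc-9-en-7-one
Product: 23 6α-[4-(tert-butyldimethylsilyloxy)benzoyloxy]-4β-(triethylsilyloxy)-5αH-dauc-8-en-7-one
Conditions: DBU (0.2 equiv), CH2Cl2, rt
Reagents that add atoms: none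
Why: Base-mediated β,γ- to α,β-enone isomerisation through the C7 dienolate (γ-protonation at C10) should give the conjugated trisubstituted enone; it removes the transient C8 centre and lets C6 settle in the α (equatorial) configuration, which avoids the C1 methyl group.

Step 15
Reactants: 23 6α-[4-(tert-butyldimethylsilyloxy)benzoyloxy]-4β-(triethylsilyloxy)-5αH-dauc-8-en-7-one
Product: 24 6α-[4-(tert-butyldimethylsilyloxy)benzoyloxy]-8α,9α-dihydroxy-4β-(triethylsilyloxy)-5αH-daucan-7-one
Conditions: OsO4 (5 mol %), N-methylmorpholine N-oxide, citric acid, tBuOH/H2O, rt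
Reagents that add atoms: osmium tetroxide, O=[Os](=O)(=O)=O; N-methylmorpholine N-oxide (terminal oxidant), C[N+]1([O-])CCOCC1; water, O
Why: Osmium-mediated syn-dihydroxylation by [3+2] osmate ester formation should occur on the α face, away from the axial C1 methyl group, and sets C8 and C9 together as the cis α,α-diol.

Step 16
Reactants: 24 6α-[4-(tert-butyldimethylsilyloxy)benzoyloxy]-8α,9α-dihydroxy-4β-(triethylsilyloxy)-5αH-daucan-7-one
Product: 25 4β,8α,9α-trihydroxy-6α-(4-hydroxybenzoyloxy)-5αH-daucan-7-one (CNP0241001.1)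
Conditions: HF·pyridine, pyridine/THF, 0 °C to rt
Reagents that add atoms: none
Why: Fluoride-mediated desilylation should remove the tertiary triethylsilyl ether and the aryl silyl ether under non-basic conditions, which avoids retro-aldol cleavage and acyl migration.

**Compound list**
1 | but-2-yn-1-ol | CC#CCO | starting material
2 | triethyl orthoacetate | CCOC(C)(OCC)OCC | starting material
3 | ethyl 3-methylpenta-3,4-dienoate | CCOC(=O)CC(C)=C=C | intermediate
4 | 3-methylpenta-3,4-dien-1-ol | OCCC(C)=C=C | intermediate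
5 | 5-iodo-3-methylpenta-1,2-diene | ICCC(C)=C=C | intermediate
6 | (R)-2-hydroxy-3-methylbutanoic acid | CC(C)[C@@H](O)C(=O)O | starting material
7 | pivalaldehyde | CC(C)(C)C=O | starting material
8 | (2R,5R)-2-tert-butyl-5-(propan-2-yl)-1,3-dioxolan-4-one | CC(C)[C@H]1O[C@@H](C(C)(C)C)OC1=O | intermediate
9 | lithium (R)-2-tert-butyl-5-(propan-2-yl)-1,3-dioxol-4-olate | CC(C)C1=C([O-])O[C@H](C(C)(C)C)O1.[Li+] | intermediate (not isolated)
10 | (2R,5R)-2-tert-butyl-5-(3-methylpenta-3,4-dien-1-yl)-5-(propan-2-yl)-1,3-dioxolan-4-one | CC(C)[C@@]1(CCC(C)=C=C)O[C@@H](C(C)(C)C)OC1=O | intermediate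
11 | (2R)-5-methyl-2-(propan-2-yl)hepta-5,6-diene-1,2-diol | CC(C)[C@](CO)(O)CCC(C)=C=C | intermediate
12 | (2R)-2-hydroxy-5-methyl-2-(propan-2-yl)hepta-5,6-dienal | CC(C)[C@](C=O)(O)CCC(C)=C=C | intermediate
13 | diethyl (2-oxobutyl)phosphonate | CCC(=O)CP(=O)(OCC)OCC | starting material
14 | (4E,6R)-6-hydroxy-9-methyl-6-(propan-2-yl)undeca-4,9,10-trien-3-one | CCC(=O)/C=C/[C@](O)(C(C)C)CCC(C)=C=C | intermediate
15 | (2Z,4E,6R)-9-methyl-6-(propan-2-yl)-3,6-bis(triethylsilyloxy)undeca-2,4,9,10-tetraene | C/C=C(O[Si](CC)(CC)CC)/C=C/[C@](O[Si](CC)(CC)CC)(C(C)C)CCC(C)=C=C | intermediate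
16 | 4β,7-bis(triethylsilyloxy)-5αH-dauca-6,9-diene | CC(C)[C@]1(O[Si](CC)(CC)CC)CC[C@]2(C)C=C[C@@H](C)C(O[Si](CC)(CC)CC)=C[C@H]21 | intermediate
17 | 6α,7α-epoxy-4β,7β-bis(triethylsilyloxy)-5αH-dauc-9-ene | CC(C)[C@]1(O[Si](CC)(CC)CC)CC[C@]2(C)C=C[C@@H](C)[C@]3(O[Si](CC)(CC)CC)O[C@@H]3[C@H]21 | intermediate (not isolated)
18 | 6α-hydroxy-4β-(triethylsilyloxy)-5αH-dauc-9-en-7-one | CC(C)[C@]1(O[Si](CC)(CC)CC)CC[C@]2(C)C=C[C@@H](C)C(=O)[C@H](O)[C@H]21 | intermediate
19 | 4-hydroxybenzoic acid | O=C(O)c1ccc(O)cc1 | starting material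
20 | tert-butyldimethylsilyl 4-(tert-butyldimethylsilyloxy)benzoate | CC(C)(C)[Si](C)(C)OC(=O)c1ccc(O[Si](C)(C)C(C)(C)C)cc1 | intermediate (not isolated)
21 | 4-(tert-butyldimethylsilyloxy)benzoic acid | CC(C)(C)[Si](C)(C)Oc1ccc(C(=O)O)cc1 | intermediate
22 | 6α-[4-(tert-butyldimethylsilyloxy)benzoyloxy]-4β-(triethylsilyloxy)-5αH-dauc-9-en-7-one | CC(C)[C@]1(O[Si](CC)(CC)CC)CC[C@]2(C)C=C[C@@H](C)C(=O)[C@H](OC(=O)c3ccc(O[Si](C)(C)C(C)(C)C)cc3)[C@H]21 | intermediate
23 | 6α-[4-(tert-butyldimethylsilyloxy)benzoyloxy]-4β-(triethylsilyloxy)-5αH-dauc-8-en-7-one | CC(C)[C@]1(O[Si](CC)(CC)CC)CC[C@]2(C)CC=C(C)C(=O)[C@H](OC(=O)c3ccc(O[Si](C)(C)C(C)(C)C)cc3)[C@H]21 | intermediate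
24 | 6α-[4-(tert-butyldimethylsilyloxy)benzoyloxy]-8α,9α-dihydroxy-4β-(triethylsilyloxy)-5αH-daucan-7-one | CC(C)[C@]1(O[Si](CC)(CC)CC)CC[C@]2(C)C[C@H](O)[C@](C)(O)C(=O)[C@H](OC(=O)c3ccc(O[Si](C)(C)C(C)(C)C)cc3)[C@H]21 | intermediate
25 | 4β,8α,9α-trihydroxy-6α-(4-hydroxybenzoyloxy)-5αH-daucan-7-one (CNP0241001.1) | CC(C)[C@]1(O)CC[C@]2(C)C[C@H](O)[C@](C)(O)C(=O)[C@H](OC(=O)c3ccc(O)cc3)[C@H]21 | target

**Step count and risks**
Total step count: 16. Longest linear sequence: 14 steps (1 to 25 through steps 1–3, 5–11 and 13–16).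

Step 10 (key cycloaddition). What may go wrong: the cycloheptenyl gold carbene may rearrange by 1,2-alkyl shift from the quaternary C1 to ring-contracted (4+2)-type products, the cationic gold may ionise the allylic C4 silyl ether, or the C4 centre may discriminate the diene faces poorly. The fallback sets out from 15 and comes back at 16, and it replaces the metal carbene by a metal-free allyl cation (4+3) cycloaddition of an allylic alcohol, a known cationic route to hydroazulenes. Chemoselective hydroboration of the allene of 15 with 9-BBN (THF, 0 °C) should give the B-allyl-9-borabicyclo[3.3.1]nonane F1, and anhydrous oxidation with Me3NO (3 equiv) followed by hydrolytic work-up the allylic alcohol F2, whose C2=C3 alkene geometry is irrelevant. Treatment of F2 with Tf2O and 2,6-lutidine in CH2Cl2 at −78 °C should ionise it to the same C1–C10–C9 allyl cation without a metal at C10; this cation adds across the silyloxydiene, and loss of a C9 proton from the resulting C10 cation returns 16.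

Step 14 (enone conjugation). What may go wrong: enolisation towards C6 may trigger acyl migration onto the C7 oxygen, or the β,γ/α,β equilibrium may stop short of full conjugation. The fallback sets out from 16 and comes back at 23, and it moves the conjugation ahead of the C6 oxygenation so that no α-acyloxy ketone meets base. K2CO3 in MeOH should cleave the enol silane and conjugate the alkene to give 4β-(triethylsilyloxy)-5αH-dauc-8-en-7-one F3. Kinetic deprotonation at C6 with LiN(SiMe3)2 (THF, −78 °C) gives the lithium cross-conjugated dienolate F4, and oxidation with 2-(phenylsulfonyl)-3-phenyloxaziridine from the α face, followed by an NH4Cl quench, should give 6α-hydroxy-4β-(triethylsilyloxy)-5αH-dauc-8-en-7-one F5. Esterification of F5 with 21 (DCC, DMAP) gives 23.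

Step 11 (Rubottom oxidation). What may go wrong: the oxidant may approach the enol silane from the β face, anti to the α-oriented isopropyl group on C4, so that C6 is formed with the wrong configuration. The fallback sets out from 16 and comes back at 22, and it replaces acylation with retention by esterification with inversion. The same oxidation would then give the 6β,7β-epoxy-4β,7α-bis(triethylsilyloxy)-5αH-dauc-9-ene F6 and, after hydrolysis, 6β-hydroxy-4β-(triethylsilyloxy)-5αH-dauc-9-en-7-one F7. Mitsunobu esterification of F7 with 21 (PPh3, diisopropyl azodicarboxylate, toluene, 0 °C to rt) should invert C6 by SN2 displacement next to the carbonyl group and give 22.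

Further compounds
F1 | step 10 | 9-[(6R,7E,9Z)-3-methyl-6-(propan-2-yl)-6,9-bis(triethylsilyloxy)undeca-2,7,9-trien-1-yl]-9-borabicyclo[3.3.1]nonane (C2=C3 geometry mixed) | C/C=C(O[Si](CC)(CC)CC)/C=C/[C@](O[Si](CC)(CC)CC)(C(C)C)CCC(C)=CCB1C2CCCC1CCC2
F2 | step 10 | (6R,7E,9Z)-3-methyl-6-(propan-2-yl)-6,9-bis(triethylsilyloxy)undeca-2,7,9-trien-1-ol (C2=C3 geometry mixed) | C/C=C(O[Si](CC)(CC)CC)/C=C/[C@](O[Si](CC)(CC)CC)(C(C)C)CCC(C)=CCO
F3 | step 14 | 4β-(triethylsilyloxy)-5αH-dauc-8-en-7-one | CC(C)[C@]1(O[Si](CC)(CC)CC)CC[C@]2(C)CC=C(C)C(=O)C[C@H]21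
F4 | step 14 | lithium 4β-(triethylsilyloxy)-5αH-dauca-6,8-dien-7-olate | CC(C)[C@]1(O[Si](CC)(CC)CC)CC[C@]2(C)CC=C(C)C([O-])=C[C@H]21.[Li+]
F5 | step 14 | 6α-hydroxy-4β-(triethylsilyloxy)-5αH-dauc-8-en-7-one | CC(C)[C@]1(O[Si](CC)(CC)CC)CC[C@]2(C)CC=C(C)C(=O)[C@H](O)[C@H]21
F6 | step 11 | 6β,7β-epoxy-4β,7α-bis(triethylsilyloxy)-5αH-dauc-9-ene | CC(C)[C@]1(O[Si](CC)(CC)CC)CC[C@]2(C)C=C[C@@H](C)[C@@]3(O[Si](CC)(CC)CC)O[C@H]3[C@H]21
F7 | step 11 | 6β-hydroxy-4β-(triethylsilyloxy)-5αH-dauc-9-en-7-one | CC(C)[C@]1(O[Si](CC)(CC)CC)CC[C@]2(C)C=C[C@@H](C)C(=O)[C@@H](O)[C@H]21
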